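Slowness was the first thing the dusk run showed: after 5.00 h it still held 5.6 % as free monomer, with 76.8 % in chains.

| flask | free monomer | protic impurity | initiator | remark | time |
|---|---|---|---|---|---|
| dusk | 2.5 M | 1.8 M | 0.51 mol% | run made earlier |  |
| flask | 1.8 M | 1.80 M | 0.51 mol% |  | 6.0 h |

dusk run (percent of the free monomer charged)

| time / h | monomer in chains / % | free monomer / % |
|---|---|---|
| 0.667 | 8.5 | 84.9 |
| 1.50 | 29.9 | 58.5 |
| 3.00 | 60.5 | 23.8 |
| 5.00 | 76.8 | 5.6 |

(scatter of a reading: 0.3 percentage points)

- the average divides the monomer in chains by the number of chains begun, living and dead together
- the earlier runs do not show the number of chains; that part of a forecast is a guess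
- no earlier run changes the charge of initiator; that part of a forecast is a guess

* whether the average number of monomer units in a chain (chains begun, living or dead) reaches 100 by 6.0 h (no / yes)
* average number of monomer units in a chain (chains begun, living or dead) at 6.0 h

I reckoned from the initiator, charged at 0.51 mol% of the free monomer. Its balance allows no more chains than its charge, so the average length is at least the fraction in chains divided by that loading. Length 100 is therefore assured once the fraction in chains passes 51.0 %, the floor fraction. The dusk run, with the same loading, stood at 29.9 % at 1.50 h and at 60.5 % at 3.00 h.

Two amounts then mattered in the flask: this floor and the fraction it would reach. I assumed that the flask's growth clock stretched with the charge, so its 6.0 h matched 4.32 h of the dusk run. As a cautious stand-in I took the earlier dusk reading at 3.00 h and raised its ratio of missing monomer to monomer in chains by the ratio of charges. That gave 56.0 %, which is above the floor, so I answered yes. The length would be at least 110, and how far above that was a guess.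

The forecast said yes, with 310 (from 190 to 420), and argued: “Even if every initiator molecule started a chain, DP≈137, so 100 is passed”.

The flask gave yes, with an average length of 221.

    free monomer + initiator → living end + monomer in chains (k = 0.190 M⁻¹ h⁻¹)
    free monomer + living end → monomer in chains + living end, rate k2*[living end]*[free monomer] (k = 79.0 M⁻¹ h⁻¹)
    protic impurity + free monomer → quenched substrate (k = 0.0550 M⁻¹ h⁻¹)

At 2.38 h the flask used free monomer 4.1 times as fast for chains as for quenched substrate. At 6.00 h it held 67.9 % in chains against 23.4 % as quenched substrate, above the floor of 51.0 %, and with 40 % of the initiator still unbound, the fraction in chains divided by the initiator used gives 222 units per chain.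

Readings and results were generated by integration for an exercise; noise was put on by code.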